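## Retrosynthetic overview

1. Target ⇐ butanoyl ketone (C3=C4 introduced last by silyl enol ether dehydrogenation) ⇐ α-methylene γ-lactone (C11 set by hydrogenation) ⇐ cyclocarbonylation of a cis pair, C6 hydroxyl and C7 ethynyl.
2. C7 ethynyl and C10 methyl ⇐ two cis aldehydes (C11, C14) from ozonolysis of an etheno bridge C11=C14 in a bicyclo[3.2.2]nonene; the C1 hydroxyl masks C11 as a lactol and so tells them apart.
3. trans C1–OH / C5–O-isobutyryl ⇐ epoxide of a 1-butanoylcycloalkene (C1=C5) opened at C5 by isobutyrate; the epoxide face is set by the C6 hydroxyl and the bicycle; the acyl group enters by enol triflate/aldehyde coupling.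
4. Key disconnection: bicyclo[3.2.2]nona-3,6-dien-2-one ⇐ tropone + ethylene, [4+2], forming C8–C7 and C9–C10 together. Enabling feature: the methyl carbon C14 on C10 and the lactone α-carbon C11 on C7 are cis and 1,4-related across the cycloheptane; bonded to each other they close, with C10–C1–C5–C6–C7, a second seven-membered ring, which at the trienone level is tropone with C10 and C7 as diene termini.
5. Ring order: cycloheptane of the target together with a temporary cyclohexene C10–C9–C8–C7–C11=C14 (step 1) → cyclohexene cut (step 12) → γ-lactone (step 15).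

Key step: step 1

Remark on numbering (used for every compound): C1 = ring carbon that becomes the carbinol; C5, C6 = the two O-bearing CH; C7 = ring-fusion CH; C8, C9 = the CH2–CH2 unit; C10 = CH bearing methyl C14; C11, C12, C13 = lactone α-carbon, carbonyl, methyl; C2, C3, C4, C15 = the four-carbon acyl chain. "Syn" and "anti" refer to the etheno bridge C11=C14; after its cleavage the syn face is the face that carries C11 and C14 (β).

Remark on the chemistry: compounds 3 to 5 are racemic and the absolute configuration is selected in step 3; their SMILES show the enantiomer that is carried on.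

## Route

Step 1
Reactants: 1 tropone; 2 ethylene
Product: 3 (±)-bicyclo[3.2.2]nona-3,6-dien-2-one
Conditions: ethylene (ca. 100 bar, steel autoclave), toluene, BHT (cat.), 150 °C
Reagents that add atoms: none
Why: Thermal, concerted, suprafacial [4+2] cycloaddition (Diels–Alder) in which the C10=C14–C11=C7 diene of tropone (its carbons 2 to 5) takes up ethylene across C10 and C7, so that C9–C10 and C8–C7 form together. The closest known reaction type is the Diels–Alder addition of tropone to simple and activated alkenes under heat and pressure, which gives bicyclo[3.2.2]nona-3,6-dien-2-ones. The new seven-membered carbocycle C1–C10–C9–C8–C7–C6–C5 (the ring of the target) and the six-membered ring C10–C9–C8–C7–C11=C14 are both closed by this one intermolecular cycloaddition through a boat-like six-centre transition state. C10 and C7 become bridgeheads, so C14 and C11 are locked on one face (the later cis relation of the C10 methyl and the lactone α-carbon); the adduct is racemic and the absolute configuration is selected in step 3. The step needs periselectivity for [4+2] over [6+4] and [8+2] modes and over dimerisation of tropone; the two diene units of tropone are equivalent by symmetry and ethylene is symmetric, so no regio- or endo/exo question arises, and excess ethylene under pressure with a radical inhibitor should hold back dimerisation.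

Step 2
Reactants: 3 (±)-bicyclo[3.2.2]nona-3,6-dien-2-one
Product: 5 (±)-4-hydroxybicyclo[3.2.2]non-6-en-2-one (hydroxyl on C6 syn to the etheno bridge), via boryl ketone 4 (not isolated)
Conditions: B2pin2, CuCl (5 mol %), DPEphos (5 mol %), NaOt-Bu (10 mol %), MeOH (2 equiv), THF, rt; then 30 % H2O2, aq. NaHCO3, 0 °C
Reagents that add atoms: hydrogen peroxide, OO (oxygen on C6); bis(pinacolato)diboron, CC1(C)OB(OC1(C)C)B1OC(C)(C)C(C)(C)O1 (boryl group of 4 only)
Why: Copper-catalysed conjugate borylation of the enone followed by stereoretentive C–B oxidation; the boryl copper species should add to C6 from the less hindered face syn to the etheno bridge (the ethano bridge turns a hydrogen towards the other face), which places the C6 oxygen on the face of C11 as the cis-fused lactone requires.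

Step 3
Reactants: 5 (±)-4-hydroxybicyclo[3.2.2]non-6-en-2-one
Product: 6 (4S)-4-hydroxybicyclo[3.2.2]non-6-en-2-one (unreacted enantiomer of 5)
Conditions: lipase from Burkholderia cepacia (immobilised), vinyl acetate, t-BuOMe, 30 °C, to just over half conversion; chromatography
Reagents that add atoms: none
Why: Lipase-catalysed kinetic resolution by enantioselective transesterification, in which by the empirical size rule for lipase acylations (large bridgehead carbon against CH2) the (4R)-alcohol should be acetylated faster and the wanted (4S)-alcohol is left behind; no new stereocentre is formed.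

Step 4
Reactants: 6 (4S)-hydroxy ketone
Product: 7 triethylsilyl ether of 6
Conditions: Et3SiCl, imidazole, DMF, 0 °C to rt
Reagents that add atoms: chlorotriethylsilane, CC[Si](Cl)(CC)CC
Why: Silylation of the secondary alcohol, so that the next step meets neither a free hydroxyl nor an alkoxide; no stereocentre is touched.

Step 5
Reactants: 7 silyl ether
Product: 9 enol triflate (C1–OTf, C1=C5), via potassium enolate 8 (not isolated)
Conditions: KN(SiMe3)2, THF, −78 °C; then PhNTf2, −78 to 0 °C
Reagents that add atoms: N-phenylbis(trifluoromethanesulfonimide), O=S(=O)(N(c1ccccc1)S(=O)(=O)C(F)(F)F)C(F)(F)F; potassium bis(trimethylsilyl)amide, C[Si](C)(C)[N-][Si](C)(C)C.[K+] (potassium of 8 only)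
Why: Regiospecific enolate formation and O-triflation, since C10 is a bridgehead and only C5 can be deprotonated, and at −78 °C the β-silyloxy enolate should not eliminate.

Step 6
Reactants: 9 enol triflate; 10 butanal
Product: 11 allylic alcohol (C2 carbinol, both epimers)
Conditions: CrCl2 (4 equiv), NiCl2 (2 mol %), DMF, rt
Reagents that add atoms: none
Why: Nozaki–Hiyama–Kishi coupling of an alkenyl triflate with an aldehyde, which tolerates the silyl ether and the strained alkene; the new carbinol centre C2 forms unselectively and is removed in step 7.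

Step 7
Reactants: 11 allylic alcohol
Product: 12 silyloxy enone (1-butanoyl on C1, C1=C5)
Conditions: Dess–Martin periodinane, NaHCO3, CH2Cl2, 0 °C to rt
Reagents that add atoms: none
Why: Dess–Martin oxidation of the secondary allylic alcohol removes the C2 stereocentre and makes C5 the β-carbon of an enone.

Step 8
Reactants: 12 silyloxy enone
Product: 13 hydroxy enone (free C6 hydroxyl syn to the etheno bridge)
Conditions: HF·pyridine, pyridine, THF, 0 °C
Reagents that add atoms: none
Why: Fluoride cleavage of the triethylsilyl ether frees the C6 hydroxyl that is to direct the epoxidation.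

Step 9
Reactants: 13 hydroxy enone
Product: 14 epoxy ketone (C1–C5 epoxide syn to the C6 hydroxyl and to the etheno bridge)
Conditions: t-BuOOH (in decane), BnMe3NOH (Triton B, cat.), THF, 0 °C
Reagents that add atoms: tert-butyl hydroperoxide, CC(C)(C)OO
Why: Weitz–Scheffer nucleophilic epoxidation of a γ-hydroxy enone, in which the hydroperoxide anion adds to C5 and closes onto C1 on the face syn to the free C6 hydroxyl (hydrogen-bond delivery), which is also the open face syn to the etheno bridge, so the oxygen on C1 ends cis to C14 and trans to the acyl group as in the target.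

Step 10
Reactants: 14 epoxy ketone
Product: 15 diol isobutyrate (C1–OH and C6–OH syn, C5–O-isobutyryl anti)
Conditions: i-PrCO2H (10 equiv), i-PrCO2Cs (1 equiv), DMF, 60 °C
Reagents that add atoms: isobutyric acid, CC(C)C(=O)O
Why: Epoxide opening of an α,β-epoxy ketone by a carboxylate, which should attack the secondary β-carbon C5 (C1 is quaternary and α to the ketone) with inversion, anti to the epoxide oxygen, giving the C5 ester trans to both neighbouring hydroxyls and the tertiary C1 hydroxyl with retention.

Step 11
Reactants: 15 diol isobutyrate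
Product: 16 C6 triethylsilyl ether of 15
Conditions: Et3SiCl, imidazole, DMAP (cat.), CH2Cl2, 0 °C to rt
Reagents that add atoms: chlorotriethylsilane, CC[Si](Cl)(CC)CC
Why: Selective silylation of the secondary C6 hydroxyl (the tertiary α-keto hydroxyl is inert under these conditions), so that only the C1 hydroxyl can trap an aldehyde in step 12.

Step 12
Reactants: 16 silyl ether
Product: 19 lactol aldehyde (C1–O–C11 lactol as both anomers; free C14 aldehyde), via ozonide 17 (not isolated), via hydroxy dialdehyde 18 (not isolated)
Conditions: O3, CH2Cl2, −78 °C; then PPh3, −78 °C to rt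
Reagents that add atoms: ozone, [O-][O+]=O
Why: Ozonolysis with reductive work-up cleaves the only C=C bond (C11=C14) to two aldehydes held cis on C7 and C10, and the C1 hydroxyl, syn and 1,4 to C7, should close a six-membered lactol on C11 (it cannot reach C14 without a four-membered ring), which tells the two carbonyl carbons apart.

Step 13
Reactants: 19 lactol aldehyde
Product: 21 methyl lactol (C14 now the methyl group on C10), via tosylhydrazone 20 (not isolated)
Conditions: TsNHNH2 (1.0 equiv), THF, 0 °C; then catecholborane, CHCl3, 0 °C; then NaOAc·3H2O, 60 °C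
Reagents that add atoms: 4-methylbenzenesulfonohydrazide, Cc1ccc(cc1)S(=O)(=O)NN (its atoms stay in 20 only)
Why: Deoxygenation of the free aldehyde by tosylhydrazone formation and hydride reduction (loss of sulfinate and N2 from the diazene) turns C14 into the methyl group under non-basic conditions that should not epimerise C10, while the hindered C2 ketone and the lactol should react much more slowly with the hydrazide.

Step 14
Reactants: 21 methyl lactol
Product: 23 alkynyl diol (C7 ethynyl cis to the free C6 hydroxyl), via silyl alkyne 22 (not isolated)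
Conditions: (MeO)2P(O)C(N2)C(O)Me, K2CO3, MeOH, 0 °C to rt; then 1 M HCl (pH 2), rt
Reagents that add atoms: dimethyl (1-diazo-2-oxopropyl)phosphonate, COP(=O)(OC)C(=[N+]=[N-])C(C)=O (carbon C13)
Why: Ohira–Bestmann (Seyferth–Gilbert) homologation of the lactol through its open hydroxy aldehyde adds C13 as a terminal alkyne and, run cold, should leave C7 and the hindered isobutyrate untouched, and acidification in the same flask cleaves the triethylsilyl ether.

Step 15
Reactants: 23 alkynyl diol
Product: 24 α-methylene γ-lactone (cis-fused at C6/C7)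
Conditions: PdCl2 (5 mol %), PPh3 (10 mol %), SnCl2 (10 mol %), CO (7 bar), MeCN, 75 °C
Reagents that add atoms: carbon monoxide, [C-]#[O+]
Why: Palladium-catalysed cyclocarbonylation of a homopropargylic alcohol (alkoxycarbonyl–palladium formation, syn insertion of the alkyne, protonolysis) forms C11–C12 and C12–O in one step, and the lactone is necessarily cis-fused because O6 and C11 are cis.

Step 16
Reactants: 24 α-methylene lactone
Product: 25 α-methyl lactone with butanoyl chain
Conditions: H2 (1 bar), RhCl(PPh3)3 (10 mol %), benzene–EtOH, rt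
Reagents that add atoms: none
Why: Homogeneous hydrogenation of the exocyclic α-methylene lactone (no double-bond migration with this catalyst) should deliver hydrogen to C11 from the convex face of the cis-fused bicycle, the face of H6 and H7, so that methyl C13 ends on the concave face, cis to C8, as in the target.

Step 17
Reactants: 25 α-methyl lactone with butanoyl chain
Product: 28 target CNP0149747.1, via silyl enol ether 26 (not isolated), via silyl enone 27 (not isolated)
Conditions: Me3SiOTf (2.2 equiv), Et3N, CH2Cl2, −78 to 0 °C; then Pd(OAc)2 (1.1 equiv), MeCN, rt; then 1 M HCl, THF, 0 °C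
Reagents that add atoms: trimethylsilyl triflate, C[Si](C)(C)OS(=O)(=O)C(F)(F)F (silyl groups of 26 and 27 only)
Why: Saegusa–Ito dehydrogenation, in which the butanoyl ketone can enolise only towards C3 (C1 is quaternary; the limited amount of silyl triflate at low temperature should spare the lactone and so C11), the silyl enol ether is oxidised by Pd(OAc)2 to the (E)-enone through β-hydride elimination, and mild acid removes the silyl group from the tertiary hydroxyl.

## Compound list

1 | tropone (cyclohepta-2,4,6-trien-1-one) | O=C1C=CC=CC=C1 | starting material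
2 | ethylene | C=C | starting material
3 | (±)-bicyclo[3.2.2]nona-3,6-dien-2-one (C1 ketone, C5=C6, etheno bridge C14=C11, ethano bridge C9–C8; racemate) | O=C1[C@@H]2CC[C@@H](C=C2)C=C1 | intermediate
4 | (±)-4-(pinacolatoboryl)bicyclo[3.2.2]non-6-en-2-one, boron on C6 syn to the etheno bridge (not isolated) | O=C1[C@@H]2CC[C@@H](C=C2)[C@@H](B3OC(C)(C)C(C)(C)O3)C1 | intermediate
5 | (±)-4-hydroxybicyclo[3.2.2]non-6-en-2-one, hydroxyl syn to the etheno bridge (racemate) | O=C1[C@@H]2CC[C@@H](C=C2)[C@@H](O)C1 | intermediate
6 | (4S)-4-hydroxybicyclo[3.2.2]non-6-en-2-one, hydroxyl syn to the etheno bridge (single enantiomer) | O=C1[C@@H]2CC[C@@H](C=C2)[C@@H](O)C1 | intermediate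
7 | 4-(triethylsilyloxy)bicyclo[3.2.2]non-6-en-2-one (silyl ether of 6) | O=C1[C@@H]2CC[C@@H](C=C2)[C@@H](O[Si](CC)(CC)CC)C1 | intermediate
8 | potassium enolate of 7 (C1–O−, C1=C5; not isolated) | [K+].[O-]C1[C@@H]2CC[C@@H](C=C2)[C@@H](O[Si](CC)(CC)CC)C=1 | intermediate
9 | 4-(triethylsilyloxy)bicyclo[3.2.2]nona-2,6-dien-2-yl triflate | O=S(=O)(OC1[C@@H]2CC[C@@H](C=C2)[C@@H](O[Si](CC)(CC)CC)C=1)C(F)(F)F | intermediate
10 | butanal | CCCC=O | starting material
11 | 1-[4-(triethylsilyloxy)bicyclo[3.2.2]nona-2,6-dien-2-yl]butan-1-ol (both C2 epimers) | CCCC(O)C1[C@@H]2CC[C@@H](C=C2)[C@@H](O[Si](CC)(CC)CC)C=1 | intermediate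
12 | 1-[4-(triethylsilyloxy)bicyclo[3.2.2]nona-2,6-dien-2-yl]butan-1-one | CCCC(=O)C1[C@@H]2CC[C@@H](C=C2)[C@@H](O[Si](CC)(CC)CC)C=1 | intermediate
13 | 1-(4-hydroxybicyclo[3.2.2]nona-2,6-dien-2-yl)butan-1-one, hydroxyl syn to the etheno bridge | CCCC(=O)C1[C@@H]2CC[C@@H](C=C2)[C@@H](O)C=1 | intermediate
14 | epoxy ketone: C1–C5 epoxide and C6 hydroxyl both syn to the etheno bridge, butanoyl on C1 | CCCC(=O)[C@]13[C@@H]2CC[C@@H](C=C2)[C@@H](O)[C@H]1O3 | intermediate
15 | diol isobutyrate: C1–OH and C6–OH syn, C5–O-isobutyryl anti to the etheno bridge | CCCC(=O)[C@]1(O)[C@@H]2CC[C@@H](C=C2)[C@@H](O)[C@@H]1OC(=O)C(C)C | intermediate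
16 | C6 triethylsilyl ether of 15 | CCCC(=O)[C@]1(O)[C@@H]2CC[C@@H](C=C2)[C@@H](O[Si](CC)(CC)CC)[C@@H]1OC(=O)C(C)C | intermediate
17 | ozonide of 16 (1,2,4-trioxolane over C11 and C14; not isolated) | CCCC(=O)[C@]1(O)[C@@H]2CC[C@@H](C3OOC2O3)[C@@H](O[Si](CC)(CC)CC)[C@@H]1OC(=O)C(C)C | intermediate
18 | hydroxy dialdehyde: cycloheptane with cis C11 and C14 aldehydes on C7 and C10 (not isolated) | CCCC(=O)[C@]1(O)[C@@H](C=O)CC[C@@H](C=O)[C@@H](O[Si](CC)(CC)CC)[C@@H]1OC(=O)C(C)C | intermediate
19 | lactol aldehyde: six-membered lactol C1–O–C11 (both anomers), free C14 aldehyde on C10 | CCCC(=O)[C@]1(OC2O)[C@@H](C=O)CC[C@@H]2[C@@H](O[Si](CC)(CC)CC)[C@@H]1OC(=O)C(C)C | intermediate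
20 | C14 tosylhydrazone of 19 (not isolated) | CCCC(=O)[C@]1(OC2O)[C@@H](C=NNS(=O)(=O)c3ccc(C)cc3)CC[C@@H]2[C@@H](O[Si](CC)(CC)CC)[C@@H]1OC(=O)C(C)C | intermediate
21 | methyl lactol: as 19 with C14 as the methyl group on C10 | CCCC(=O)[C@]1(OC2O)[C@@H](C)CC[C@@H]2[C@@H](O[Si](CC)(CC)CC)[C@@H]1OC(=O)C(C)C | intermediate
22 | silyl alkyne: 7β-ethynyl, 6β-OSiEt3, 1β-OH, 5α-isobutyrate, 10β-methyl, 1-butanoyl (not isolated) | CCCC(=O)[C@]1(O)[C@@H](C)CC[C@@H](C#C)[C@@H](O[Si](CC)(CC)CC)[C@@H]1OC(=O)C(C)C | intermediate
23 | alkynyl diol: 1-butanoyl-7β-ethynyl-1β,6β-dihydroxy-10β-methylcycloheptan-5α-yl isobutyrate | CCCC(=O)[C@]1(O)[C@@H](C)CC[C@@H](C#C)[C@@H](O)[C@@H]1OC(=O)C(C)C | intermediate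
24 | α-methylene γ-lactone (C6–O–C12(=O)–C11(=C13H2)–C7, cis-fused), 1-butanoyl, 1β-OH, 5α-isobutyrate | CCCC(=O)[C@]1(O)[C@@H](C)CC[C@@H]2[C@@H](OC(=O)C2=C)[C@@H]1OC(=O)C(C)C | intermediate
25 | α-methyl lactone with butanoyl chain (3,4-dihydro target; H11 cis to H7) | CCCC(=O)[C@]1(O)[C@@H](C)CC[C@@H]2[C@@H](OC(=O)[C@@H]2C)[C@@H]1OC(=O)C(C)C | intermediate
26 | trimethylsilyl enol ether of 25 with C1–OSiMe3 (not isolated) | CCC=C(O[Si](C)(C)C)[C@]1(O[Si](C)(C)C)[C@@H](C)CC[C@@H]2[C@@H](OC(=O)[C@@H]2C)[C@@H]1OC(=O)C(C)C | intermediate
27 | C1 trimethylsilyl ether of the target (not isolated) | C/C=C/C(=O)[C@]1(O[Si](C)(C)C)[C@@H](C)CC[C@@H]2[C@@H](OC(=O)[C@@H]2C)[C@@H]1OC(=O)C(C)C | intermediate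
28 | CNP0149747.1: (E)-but-2-enoyl on C1, 1β-OH, 5α-isobutyrate, 6β,7β-cis-fused α-methyl-γ-lactone (H11 cis to H7), 10β-methyl | C/C=C/C(=O)[C@]1(O)[C@@H](C)CC[C@@H]2[C@@H](OC(=O)[C@@H]2C)[C@@H]1OC(=O)C(C)C | target

## Step count and risks

Total step count: 17. Longest linear sequence: 17 steps (from tropone; ethylene and butanal are bought).

Steps most likely to fail:

Step 13. What may go wrong is loss of chemoselectivity between the two carbonyl carbons: the hydrazide may also condense at C11 through the open form of the lactol, or lactol formation may be incomplete, so that both carbons are deoxygenated. The fallback sets out from 14 and reverses the roles of the two aldehyde carbons. Ozonolysis of 14 (O3, CH2Cl2, −78 °C; PPh3), in which the C1 oxygen is still locked in the epoxide, should give through the ozonide F1 and the hydroxy dialdehyde F2 the lactol aldehyde F3, in which the C6 hydroxyl now masks C14 and C11 is the free aldehyde. Ohira–Bestmann homologation at 0 °C would give the alkyne F4, and epoxide opening with isobutyric acid under the conditions of step 10 the diol ester F5. Only then would tosylhydrazide be used, followed by catecholborane and NaOAc·3H2O; it meets a single aldehyde equivalent, the C14 lactol, and should convert it through the tosylhydrazone F6 into the methyl group while freeing the C6 hydroxyl. This is compound 23, so steps 11 and 14 are not needed.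

Step 10. What may go wrong is a slow opening by the weakly nucleophilic carboxylate, overtaken by acyl or alkyl shift of the epoxy ketone to a dicarbonyl compound or by migration of the new ester to a neighbouring hydroxyl. The fallback sets out from 14 and separates C–O bond formation from ester formation. Acid-catalysed hydrolysis (HClO4 cat., THF–H2O, 0 °C), in which water attacks C5 with inversion, would give the triol F7. Silylation of the exposed syn C6 hydroxyl (Et3SiCl, imidazole, −20 °C) would give the silyloxy diol F8, whose only remaining secondary hydroxyl, on C5, is acylated with isobutyric anhydride and DMAP. The route is rejoined at 16, so step 11 is not needed.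

Step 1. What may go wrong is thermal dimerisation and polymerisation of tropone outrunning the cycloaddition with the unactivated gaseous dienophile. The fallback sets out from 1 and uses phenyl vinyl sulfone as an activated ethylene equivalent (toluene, 130 °C), which should give the sulfonyl adduct F9 as a mixture of regio- and stereoisomers that all converge later. Conjugate borylation and oxidation as in step 2 would give, through the boryl sulfone F10, the hydroxy ketone sulfone F11. Reductive desulfonylation with Na(Hg), Na2HPO4, MeOH, −20 °C removes the sulfonyl group from every isomer alike and comes back to the route at racemic 5.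

Further compounds
F1 | step 13 | ozonide of 14 (trioxolane over C11 and C14; epoxide intact; not isolated) | CCCC(=O)[C@]14[C@@H]2CC[C@@H](C3OOC2O3)[C@@H](O)[C@H]1O4
F2 | step 13 | hydroxy dialdehyde from 14 (epoxide intact; not isolated) | CCCC(=O)[C@]13[C@@H](C=O)CC[C@@H](C=O)[C@@H](O)[C@H]1O3
F3 | step 13 | lactol aldehyde: C6–O–C14 lactol, free C11 aldehyde, C1–C5 epoxide intact | CCCC(=O)[C@]13[C@@H]2CC[C@@H](C=O)[C@@H](OC2O)[C@H]1O3
F4 | step 13 | alkyne: C7 ethynyl, C6–O–C14 lactol, C1–C5 epoxide intact | CCCC(=O)[C@]13[C@@H]2CC[C@@H](C#C)[C@@H](OC2O)[C@H]1O3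
F5 | step 13 | diol ester: C1–OH, C5 isobutyrate, C6–O–C14 lactol, C7 ethynyl | CCCC(=O)[C@]1(O)[C@@H]2CC[C@@H](C#C)[C@@H](OC2O)[C@@H]1OC(=O)C(C)C
F6 | step 13 | C14 tosylhydrazone of the open form of F5 (not isolated) | CCCC(=O)[C@]1(O)[C@@H](C=NNS(=O)(=O)c2ccc(C)cc2)CC[C@@H](C#C)[C@@H](O)[C@@H]1OC(=O)C(C)C
F7 | step 10 | triol: C1–OH and C6–OH syn, C5–OH anti to the etheno bridge, butanoyl on C1 | CCCC(=O)[C@]1(O)[C@@H]2CC[C@@H](C=C2)[C@@H](O)[C@@H]1O
F8 | step 10 | C6 triethylsilyl ether of F7 | CCCC(=O)[C@]1(O)[C@@H]2CC[C@@H](C=C2)[C@@H](O[Si](CC)(CC)CC)[C@@H]1O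
F9 | step 1 | (±)-8(9)-(phenylsulfonyl)bicyclo[3.2.2]nona-3,6-dien-2-one (isomer mixture, one regioisomer drawn) | O=C1[C@@H]2C(S(=O)(=O)c3ccccc3)C[C@@H](C=C2)C=C1
F10 | step 1 | boryl ketone sulfone (boron on C6 syn to the etheno bridge; not isolated) | O=C1[C@@H]2C(S(=O)(=O)c3ccccc3)C[C@@H](C=C2)[C@@H](B3OC(C)(C)C(C)(C)O3)C1
F11 | step 1 | hydroxy ketone sulfone (C6 hydroxyl syn to the etheno bridge) | O=C1[C@@H]2C(S(=O)(=O)c3ccccc3)C[C@@H](C=C2)[C@@H](O)C1
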